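Readings and results are calculated for substances that don't exist; the scatter is artificial.

I cannot measure the catalyst in these flasks, but at one fixed temperature the readings hold a stand-in for it.

| flask | left-handed substrate | right-handed substrate | coupling partner | precatalyst | temperature | remark | time |
|---|---|---|---|---|---|---|---|
| spring | 0.32 M | 0.32 M | 0.80 equiv | 1.6 mol% | 10 °C | run made earlier |  |
| dawn | 0.32 M | 0.32 M | 0.40 equiv | 1.6 mol% | 25 °C | run made earlier |  |
| noon | 0.32 M | 0.32 M | 1.6 equiv | 1.6 mol% | 10 °C | run made earlier |  |
| east | 0.32 M | 0.32 M | 0.800 equiv (fed, over 1.0 h) | 1.6 mol% | 25 °C | all else is in the flask from the start; the feed brings no volume worth counting | 80 min |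
| north-west | 0.32 M | 0.32 M | 0.800 equiv (fed, over 1.0 h) | 1.6 mol% |  | the addition at 5 °C, then warmed to 25 °C; the feed brings no volume worth counting | 80 min |
| south-east | 0.32 M | 0.32 M | 0.800 equiv (in portions, 3, over 1.0 h) | 1.6 mol% | 25 °C | first portion at the start, last at 1.0 h | 80 min |
| north | 0.32 M | 0.32 M | 0.800 equiv | 1.6 mol% |  | everything together at the start at 5 °C, warmed to 25 °C at 1.0 h | 80 min |
| south-west | 0.32 M | 0.32 M | 0.800 equiv | 1.6 mol% | 25 °C | everything together at the start | 80 min |

| run | time / min | left-handed product / % | left-handed substrate / % |
|---|---|---|---|
| spring | 12.0 | 0.2 | 48.9 |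
| spring | 25.0 | 1.7 | 48.3 |
| spring | 50.0 | 4.6 | 47.4 |
| spring | 80.0 | 6.1 | 42.1 |
| spring | 180 | 20.5 | 28.6 |
| dawn | 6.00 | 1.7 | 50.6 |
| dawn | 15.0 | 4.3 | 46.7 |
| dawn | 30.0 | 9.2 | 40.9 |
| dawn | 50.0 | 14.5 | 36.4 |
| dawn | 60.0 | 16.8 | 34.0 |
| noon | 25.0 | 2.0 | 48.0 |
| noon | 50.0 | 5.6 | 44.3 |
| noon | 80.0 | 13.2 | 35.5 |
| noon | 120 | 21.0 | 27.7 |

(readings scatter by 1 percentage point)

- catalyst is single-handed; left-handed substrate and right-handed substrate are mirror images of each other, charged as a racemate, each of them at the stated concentration

1. which flask leads in amount of left-handed product, in percent of the left-handed substrate and right-handed substrate together charged ("all alike" within 1.5 percentage points) (east / north-west / south-east / north / south-west / all alike)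
2. how much left-handed product is there at the end, in percent of the left-handed substrate and right-handed substrate together charged: east
3. how much left-handed product is there at the end, in percent of the left-handed substrate and right-handed substrate together charged: north-west
4. how much left-handed product is there at the end, in percent of the left-handed substrate and right-handed substrate together charged: south-east
5. how much left-handed product is there at the end, in percent of the left-handed substrate and right-handed substrate together charged: north
6. how much left-handed product is there at the end, in percent of the left-handed substrate and right-handed substrate together charged: south-west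

Dawn gives 0.0685 M⁻¹ min⁻¹ over its first 30.0 min and 0.153 M⁻¹ min⁻¹ from there to 60.0 min. I call this number, the rate of forming left-handed product divided by the mean [coupling partner][left-handed substrate], the live-catalyst gauge. Read from dawn, it climbs to twice its first value, which I take as an induction period: precatalyst is still becoming catalyst. Spring reads 0.00687 M⁻¹ min⁻¹ over 80.0 min at 10 °C, and dawn's first value, at 25 °C, is ten times that.

So I count the cold hour of north and north-west as lost and treat their warm 20.0 min as the opening of a warm flask, with the gauge g taken from dawn's first stretch. For a time t, I reckon the product as g·t·[coupling partner][left-handed substrate] divided by one plus g·t times the mean of those two starting concentrations. This gives 12.6% for both. South-west, on dawn's later gauge for the whole 80 min, gives 34.6%. Feeding moves coupling partner towards the later, stronger gauge, so I place east and south-east a little under south-west.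

The forecast, which differs from my figures, gives south-west 32%, east 25.5%, south-east 25%, north 15.5% and north-west 14.5%, and says “Feeding or portioning keeps the partner low early”.

The flasks give south-west 33.8%, east 31.3%, south-east 30.1%, north 12.8% and north-west 12.5%.

    coupling partner + catalyst + right-handed substrate → catalyst + right-handed product (k = 0.890 M⁻² min⁻¹, Ea = 64.0 kJ mol⁻¹)
    coupling partner + catalyst + left-handed substrate → catalyst + left-handed product (k = 67.7 M⁻² min⁻¹, Ea = 52.0 kJ mol⁻¹)
    precatalyst → catalyst (k = 0.0161 min⁻¹, Ea = 102 kJ mol⁻¹)
    (constants at 25 °C)

North-west ends at 12.5%, and at 60.0 min it holds 0.943% left-handed product, with 4.89% of the catalyst charged in the form of catalyst. Over its last 20.0 min, north-west's own amounts put the gauge at 0.0631 M⁻¹ min⁻¹. For a neighbouring flask, like north-west but with 1.40 equiv of coupling partner, dawn's first gauge and the same reckoning give 20.1%, and that flask ends with 20.0% left-handed product.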